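**Retrosynthetic overview**
- The C3=C4 alkene comes from syn-elimination of a sulfoxide on C4. The O1–C8a bond and the benzene ring come from an aromatising transketalisation of a quinone-monoketal adduct. The pyran closes first and the arene forms directly after it, both in the last step.
- Key disconnection C4–C4a: a γ-oxido α-sulfinyl carbanion (a sulfinyl-stabilised homoenolate, d3) adds to the β-carbon (a3) of 4,4-dimethoxy-3-methylcyclohexa-2,5-dienone.
- C3–C4: PhS(O)CH2Li opens an (S)-2,2-disubstituted terminal epoxide. Methyl phenyl sulfoxide thus serves as the one-carbon linchpin for C4.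
- C2 is set by catalytic asymmetric methylene transfer to (E,E)-farnesylacetone. The C2–O bond is never broken afterwards.

Assumption: the given SMILES corresponds to (2S), and geometrically pure (5E,9E)-farnesylacetone and 4-methoxy-3-methylphenol are bought as such.

**Step 1**
Reactants: 1 (5E,9E)-6,10,14-trimethylpentadeca-5,9,13-trien-2-one (farnesylacetone)
Product: 2 (2S)-2-methyl-2-[(3E,7E)-4,8,12-trimethyltrideca-3,7,11-trien-1-yl]oxirane
Conditions: Me3S(O)Cl, NaH, THF, reflux (ylide, 1.2 equiv); then 1, La-Li3-tris(binaphthoxide) (LLB, 5 mol %, from the BINOL antipode that gives Re-face attack; (S)-BINOL is taken here and the sense of induction is checked on the first batch), (2,4,6-(MeO)3C6H2)3P=O (5 mol %), 5 Å MS, THF, rt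
Reagents that add atoms: trimethylsulfoxonium chloride, C[S+](C)(C)=O.[Cl-]
Why: Catalytic asymmetric Corey–Chaykovsky epoxidation, in which the La/Li pocket binds ketone and ylide, distinguishes CH3 from the CH2R arm and delivers CH2 to the Re face, setting C2 as S (methyl n-alkyl ketones typically give 91–97 % ee), while the isolated trisubstituted alkenes are inert to the ylide.

**Step 2**
Reactants: 2 (2S)-epoxide; 3 methyl phenyl sulfoxide (racemic)
Product: 5 (3S,6E,10E)-3,7,11,15-tetramethyl-1-(phenylsulfinyl)hexadeca-6,10,14-trien-3-ol (1:1 at sulfur), via lithiomethyl phenyl sulfoxide 4 (not isolated)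
Conditions: 3 (1.5 equiv), LDA (1.5 equiv), THF, −78 → 0 °C; 2, 0 °C → rt, 16 h; H2O
Reagents that add atoms: none
Why: SN2 opening of the epoxide at its unsubstituted CH2 by an α-sulfinyl carbanion (a d1, formyl-anion-type reagent) leaves the C2–O bond and the S configuration untouched, and the racemic sulfur centre only gives a pair of S-epimers that converges in step 5.

**Step 3**
Reactants: 6 4-methoxy-3-methylphenol
Product: 7 4,4-dimethoxy-3-methylcyclohexa-2,5-dien-1-one
Conditions: PhI(OAc)2 (1.05 equiv), MeOH, 0 °C → rt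
Reagents that add atoms: methanol, CO
Why: Hypervalent-iodine oxidative dearomatisation of a p-alkoxyphenol, in which methanol captures the phenoxenium ion at the methoxy-bearing para carbon and turns the nucleophilic arene into an electrophilic cross-conjugated dienone; no stereocentre is formed.

**Step 4** (key step)
Reactants: 5 (3S)-γ-hydroxy sulfoxide; 7 quinone monoketal
Product: 9 5-[(3S,6E,10E)-3-hydroxy-3,7,11,15-tetramethyl-1-(phenylsulfinyl)hexadeca-6,10,14-trien-1-yl]-4,4-dimethoxy-3-methylcyclohex-2-en-1-one (diastereomer mixture at ring C5, side-chain C1 and S), via dilithiated hydroxy sulfoxide 8 (not isolated)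
Conditions: LDA (2.2 equiv), THF–DMPU 5:1, −78 → −40 °C; 7 (1.3 equiv), −78 → −20 °C; AcOH, −78 °C
Reagents that add atoms: none
Why: Proposed new method: the γ-oxido α-sulfinyl carbanion is a homoenolate (d3) equivalent in which C4, normally the acceptor β-carbon, acts as donor, and the DMPU-separated ion pair together with reversible 1,2-addition should funnel it to the only unsubstituted β-carbon of the dienone (the other carries CH3), so two carbons that are both acceptors in normal polarity are joined; the closest known reaction types are Michael additions of sulfonyl-, cyano- and nitro-stabilised carbanions to quinone monoketals (first stage of Hauser–Kraus annulations) and 1,4-additions of organolithiums to carbonyl-blocked quinone monoketals; the new stereocentres are erased in step 5 and C2 is untouched.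

**Step 5**
Reactants: 9 Michael adduct
Product: 11 (2S)-2,8-dimethyl-2-[(3E,7E)-4,8,12-trimethyltrideca-3,7,11-trien-1-yl]-2H-chromen-6-ol, via 4-sulfinylchroman-6-ol 10 (not isolated)
Conditions: CSA (10 mol %), 4 Å MS, toluene, rt; then NaHCO3, P(OMe)3 (2 equiv), 70 °C, Ar, dark
Reagents that add atoms: none
Why: Transketalisation–aromatisation followed by sulfoxide syn-elimination (Ei): the ketal oxocarbenium ion is trapped by the tertiary OH in a six-membered ring, the sieves remove MeOH, and loss of the second MeOH plus enolisation gives the phenol with the original C2–O bond (retention at C2); after the acid is neutralised, the C4 sulfoxide can only take a C3–H, giving the ring-cis C3=C4 alkene without any cation next to the polyene.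

**Compound list**
1 | (5E,9E)-6,10,14-trimethylpentadeca-5,9,13-trien-2-one | CC(C)=CCC/C(C)=C/CC/C(C)=C/CCC(C)=O | starting material
2 | (2S)-2-methyl-2-[(3E,7E)-4,8,12-trimethyltrideca-3,7,11-trien-1-yl]oxirane | CC(C)=CCC/C(C)=C/CC/C(C)=C/CC[C@@]1(C)CO1 | intermediate
3 | methyl phenyl sulfoxide (racemic) | CS(=O)c1ccccc1 | starting material
4 | lithiomethyl phenyl sulfoxide | [Li]CS(=O)c1ccccc1 | intermediate
5 | (3S,6E,10E)-3,7,11,15-tetramethyl-1-(phenylsulfinyl)hexadeca-6,10,14-trien-3-ol | CC(C)=CCC/C(C)=C/CC/C(C)=C/CC[C@](C)(O)CCS(=O)c1ccccc1 | intermediate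
6 | 4-methoxy-3-methylphenol | COc1ccc(O)cc1C | starting material
7 | 4,4-dimethoxy-3-methylcyclohexa-2,5-dien-1-one | COC1(OC)C=CC(=O)C=C1C | intermediate
8 | O,C1-dilithio derivative of 5 | CC(C)=CCC/C(C)=C/CC/C(C)=C/CC[C@](C)(O[Li])CC([Li])S(=O)c1ccccc1 | intermediate
9 | 5-[(3S,6E,10E)-3-hydroxy-3,7,11,15-tetramethyl-1-(phenylsulfinyl)hexadeca-6,10,14-trien-1-yl]-4,4-dimethoxy-3-methylcyclohex-2-en-1-one | CC(C)=CCC/C(C)=C/CC/C(C)=C/CC[C@](C)(O)CC(S(=O)c1ccccc1)C1CC(=O)C=C(C)C1(OC)OC | intermediate
10 | (2S)-2,8-dimethyl-4-(phenylsulfinyl)-2-[(3E,7E)-4,8,12-trimethyltrideca-3,7,11-trien-1-yl]-3,4-dihydro-2H-chromen-6-ol | CC(C)=CCC/C(C)=C/CC/C(C)=C/CC[C@@]1(C)CC(S(=O)c2ccccc2)c2cc(O)cc(C)c2O1 | intermediate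
11 | (2S)-2,8-dimethyl-2-[(3E,7E)-4,8,12-trimethyltrideca-3,7,11-trien-1-yl]-2H-chromen-6-ol | CC(C)=CCC/C(C)=C/CC/C(C)=C/CC[C@@]1(C)C=Cc2cc(O)cc(C)c2O1 | target

**Total steps:** 5. **Longest linear sequence:** 4 (steps 1, 2, 4, 5).

**Steps most likely to fail, in order of risk: 4, 5, 1**

(i) In the conjugate addition of step 4, the basic dianion may add 1,2, deprotonate the vinylogous methyl group of 7, or reduce 7.
- The fallback sets out from epoxide 2 and comes back at 10. It puts C4 on the arene from the start and closes O1–C8a by metal catalysis.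
- 4-Bromo-3,5-dimethylphenol F1 is silylated (TIPSCl, imidazole) to (4-bromo-3,5-dimethylphenoxy)triisopropylsilane F2.
- One of the two equivalent methyl groups is brominated (NBS, AIBN) to give the benzylic bromide F3, which PhSNa converts into the benzyl phenyl sulfide F4.
- The α-thio carbanion of F4 (LiTMP) opens 2 at CH2 to give the γ-hydroxy sulfide F5.
- Pd-catalysed intramolecular C–O coupling of the tertiary alcohol with the aryl bromide (Buchwald-type etherification, Cs2CO3) gives the 4-(phenylthio)chroman silyl ether F6.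
- H2O2 in HFIP oxidises sulfur only, giving the sulfoxide F7, and TBAF releases 10.

(ii) In the first half of step 5, the oxocarbenium ion may lose its proton before the tertiary OH is incorporated, so that OMe stays on the ring.
- The fallback sets out from 9 and comes back at 10.
- Plain acid aromatisation is accepted and gives the open-chain 4-methoxyphenol F8.
- PhI(OAc)2 in MeCN, with no external nucleophile, re-oxidises F8 to the phenoxenium ion. The tertiary OH traps it at the methoxy-bearing carbon to give the cyclic 8a-methoxy dienone F9.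
- Ascorbic acid in aqueous MeOH reduces F9 with loss of MeOH to 10 (tocopherone-to-tocopherol type reduction, C2–O retained).

(iii) In step 1, the enantioselectivity on this long lipophilic ketone may fall short.
- The fallback sets out from 1 and comes back at 2.
- Ordinary Corey–Chaykovsky methylenation gives the racemic epoxide F10.
- Kinetic resolution with TMSN3 and a chiral (salen)Cr–N3 complex consumes the R enantiomer as the azido silyl ether F11 and leaves 2.
- The same resolution can polish 2 obtained from step 1 to >99 % ee.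

**Further compounds**
F1 | step 4 | 4-bromo-3,5-dimethylphenol | Cc1cc(O)cc(C)c1Br
F2 | step 4 | (4-bromo-3,5-dimethylphenoxy)triisopropylsilane | Cc1cc(O[Si](C(C)C)(C(C)C)C(C)C)cc(C)c1Br
F3 | step 4 | [4-bromo-3-(bromomethyl)-5-methylphenoxy]triisopropylsilane | Cc1cc(O[Si](C(C)C)(C(C)C)C(C)C)cc(CBr)c1Br
F4 | step 4 | {4-bromo-3-methyl-5-[(phenylthio)methyl]phenoxy}triisopropylsilane | Cc1cc(O[Si](C(C)C)(C(C)C)C(C)C)cc(CSc2ccccc2)c1Br
F5 | step 4 | (3S,6E,10E)-1-[2-bromo-3-methyl-5-(triisopropylsilyloxy)phenyl]-3,7,11,15-tetramethyl-1-(phenylthio)hexadeca-6,10,14-trien-3-ol | CC(C)=CCC/C(C)=C/CC/C(C)=C/CC[C@](C)(O)CC(Sc1ccccc1)c1cc(O[Si](C(C)C)(C(C)C)C(C)C)cc(C)c1Br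
F6 | step 4 | (2S)-2,8-dimethyl-4-(phenylthio)-6-(triisopropylsilyloxy)-2-[(3E,7E)-4,8,12-trimethyltrideca-3,7,11-trien-1-yl]chroman | CC(C)=CCC/C(C)=C/CC/C(C)=C/CC[C@@]1(C)CC(Sc2ccccc2)c2cc(O[Si](C(C)C)(C(C)C)C(C)C)cc(C)c2O1
F7 | step 4 | (2S)-2,8-dimethyl-4-(phenylsulfinyl)-6-(triisopropylsilyloxy)-2-[(3E,7E)-4,8,12-trimethyltrideca-3,7,11-trien-1-yl]chroman | CC(C)=CCC/C(C)=C/CC/C(C)=C/CC[C@@]1(C)CC(S(=O)c2ccccc2)c2cc(O[Si](C(C)C)(C(C)C)C(C)C)cc(C)c2O1
F8 | step 5 | 3-[(3S,6E,10E)-3-hydroxy-3,7,11,15-tetramethyl-1-(phenylsulfinyl)hexadeca-6,10,14-trien-1-yl]-4-methoxy-5-methylphenol | CC(C)=CCC/C(C)=C/CC/C(C)=C/CC[C@](C)(O)CC(S(=O)c1ccccc1)c1cc(O)cc(C)c1OC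
F9 | step 5 | (2S)-8a-methoxy-2,8-dimethyl-4-(phenylsulfinyl)-2-[(3E,7E)-4,8,12-trimethyltrideca-3,7,11-trien-1-yl]-2,3,4,8a-tetrahydro-6H-chromen-6-one | CC(C)=CCC/C(C)=C/CC/C(C)=C/CC[C@@]1(C)CC(S(=O)c2ccccc2)C2=CC(=O)C=C(C)C2(OC)O1
F10 | step 1 | rac-2-methyl-2-[(3E,7E)-4,8,12-trimethyltrideca-3,7,11-trien-1-yl]oxirane | CC(C)=CCC/C(C)=C/CC/C(C)=C/CCC1(C)CO1
F11 | step 1 | {[(2R,5E,9E)-1-azido-2,6,10,14-tetramethylpentadeca-5,9,13-trien-2-yl]oxy}trimethylsilane | CC(C)=CCC/C(C)=C/CC/C(C)=C/CC[C@](C)(CN=[N+]=[N-])O[Si](C)(C)C
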